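Partner put into a closed flask stays on the books, free or carried in what was made from it, so I need the number of partners each product molecule carries. Here are the flasks and the runs so far:

| flask | substrate | partner | remark | time |
|---|---|---|---|---|
| Tuesday's | 0.25 M | 0.25 M (in portions, 4) | the very flask that is asked about, followed so far; portions every 6.0 s |  |
| Friday's | 0.12 M | 0.25 M (in portions, 4) | run made earlier; portions every 6.0 s |  |
| flask | 0.25 M | 0.250 M (in portions, 4) | the portions of partner follow each other after 6.0 s, the first at the start | 2.0 min |

- Tuesday's (time / s: target / %, intermediate B / %): 10.0: 0, 2.1; 12.0: 0.4, 3.2; 20.0: 2.4, 10.3; 25.0: 3.7, 14.6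
- Friday's (time / s: target / %, intermediate B / %): 15.0: 1.5, 7.1; 30.0: 7.1, 26.3; 40.0: 10.8, 33.7; 60.0: 14.4, 40.9; 80.0: 16.4, 43.4

(scatter of a reading: 0.3 percentage points)

- a reading or a percentage of target counts all its forms, free or not
- the concentration of target that is asked is that of its free form alone

* concentration of target (only what is free in solution) at 2.0 min, in M
* concentration of intermediate B at 2.0 min, in M
* concentration of substrate at 2.0 min, in M

I read that number, ν, from the start of Tuesday's run. Partner arrives in portions, so the amount charged so far climbs a staircase. Let Q be the area under that staircase, in portions times seconds: 14.0 s at 10.0 s and 18.0 s at 12.0 s. While substrate stays near its charge and the partner used stays small against the partner charged, product made through one partner step grows as Q, and through two steps in a row as Q squared. In logarithms, then, ν is the slope of ln(product) against ln(Q).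

Counting intermediate B plus target as product, the slope between those two readings is 2.14. Out to 20.0 s, where Q is 44.0 s, it reads 1.57. Both readings are rough, but both are above one, so I take two partners per product.

That gives the partner ceiling, half the partner charge over the substrate charge: 50.0% for Tuesday's flask. It is below 100%, so I expect partner to be the limiting reagent there, with product held under 0.125 M.

The forecast gives 0.025 M free target, 0.075 M intermediate B and 0.145 M substrate, on the reading “I read this as A + partner → B → target”. My count differs in taking two partners, though the forecast's free target plus intermediate B, 0.100 M, stays under my limit.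

Tuesday's flask gives 0.0196 M free target, 0.0497 M intermediate B and 0.103 M substrate at 2.0 min, by this scheme:

    substrate + partner → intermediate A (k = 0.199 M⁻¹ s⁻¹)
    partner + intermediate A → intermediate B (k = 0.573 M⁻¹ s⁻¹)
    intermediate B ⇌ target (K = 0.384, k = 0.0534 s⁻¹)
    2 substrate → self-condensation product (k = 1.73 × 10⁻⁴ M⁻¹ s⁻¹)
    crystals ⇌ target, rate k5*(cs5 - [target]) while solid is left; crystals form when [target] > cs5 (solubility = 45.0 mM, k = 1.47 s⁻¹)
    intermediate B → decomposed reagent (k = 0.00601 s⁻¹)

Partner is down to 0.41% of its charge, while substrate stands at 41% of its own. Intermediate B, target and decomposed reagent carry two partners each and intermediate A carries one, so 19.9%, 7.86%, 13.2% and, for intermediate A at its one partner, 8.88% sum to 49.8%, against the ceiling of 50.0%. The neighbouring flask with 0.62 M of partner has a ceiling of 124%, and there substrate falls to 1.25% while 20.7% of the partner remains.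

(The runs stem from a simulated flask from invented constants, noise included.)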